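**Retrosynthetic overview**

1. Azulene numbering is used for all bicyclic compounds: C3 is the carbinol carbon with the isopropyl group, C3a–H and C8a–CH3 are the ring-fusion carbons, C4 is the ester carbon, C6 is the carbinol carbon with the methyl group, and C7=C8 is the ring double bond.
2. Endgame: target ⇐ phenol silyl ether 22 ⇐ allylic hydroxylation of C6–H in 21 ⇐ acylation of O4 in diol 19 ⇐ hydroxyl-directed reduction of the C4 ketone 18.
3. Key disconnection: C3a–C8a together with C6–C7, a gold-catalysed intramolecular (4+3) cycloaddition of the acyclic allene–silyloxydiene 16. The five-membered ring closes first through C3a–C8a, and the seven-membered ring follows through C6–C7 in the same operation.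
4. Enabling feature: the quaternary C8a with its methyl group is flanked by the C7=C8 double bond of the seven-membered ring, the footprint of a 1,1-disubstituted allene C8a=C8=C7. O4 sits on the carbon next to C3a–H, the footprint of the enol silane of a C3a=C4–C5=C6 diene. C1–C2–C3 of the five-membered ring is a three-atom tether between the two.
5. 16 ⇐ β-hydroxy enone 15 ⇐ SmI2 opening of epoxy enone 14 ⇐ Sharpless epoxidation of allylic alcohol 10 (sets C3) ⇐ Negishi coupling of enol triflate 7 with the homoallenyl zinc reagent made from but-2-yn-1-ol.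

Key step: step 13

**Route**

Step 1
Reactants: 1 but-2-yn-1-ol
Product: 3 ethyl 3-methylpenta-3,4-dienoate, via ketene acetal 2 (not isolated)
Conditions: MeC(OEt)3, EtCO2H (cat.), 140 °C, removal of EtOH
Reagents that add atoms: triethyl orthoacetate, CC(OCC)(OCC)OCC
Why: Johnson–Claisen rearrangement: the propargylic mixed ketene acetal undergoes a [3,3] shift that turns the alkyne into the 1,1-disubstituted allene and attaches the two-carbon ester arm.

Step 2
Reactants: 3 ethyl 3-methylpenta-3,4-dienoate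
Product: 4 3-methylpenta-3,4-dien-1-ol
Conditions: LiAlH4, Et2O, 0 °C
Reagents that add atoms: none
Why: Hydride reduction of the ester to the primary alcohol at low temperature should leave the isolated allene untouched.

Step 3
Reactants: 4 3-methylpenta-3,4-dien-1-ol
Product: 5 5-iodo-3-methylpenta-1,2-diene
Conditions: I2, PPh3, imidazole, CH2Cl2, 0 °C
Reagents that add atoms: iodine, [I][I]
Why: Appel iodination of the primary alcohol under near-neutral conditions that should not isomerise the allene.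

Step 4
Reactants: 6 methyl 4-methyl-3-oxopentanoate
Product: 7 methyl (2Z)-4-methyl-3-{[(trifluoromethyl)sulfonyl]oxy}pent-2-enoate
Conditions: Tf2O, aq. LiOH, toluene, 5 °C
Reagents that add atoms: trifluoromethanesulfonic anhydride, O=S(=O)(OS(=O)(=O)C(F)(F)F)C(F)(F)F
Why: O-Triflation of the lithium-chelated enolate of the β-keto ester should give the (Z)-enol triflate, which fixes the alkene geometry for the later epoxidation.

Step 5
Reactants: 5 5-iodo-3-methylpenta-1,2-diene; 7 methyl (2Z)-4-methyl-3-{[(trifluoromethyl)sulfonyl]oxy}pent-2-enoate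
Product: 9 methyl (2E)-6-methyl-3-(propan-2-yl)octa-2,6,7-trienoate, via alkylzinc iodide 8 (not isolated)
Conditions: Zn, LiCl, THF, 40 °C; then 7, Pd(dppf)Cl2 (3 mol%), THF, 50 °C
Reagents that add atoms: none
Why: Negishi coupling: zinc insertion into the primary iodide and palladium-catalysed sp3–sp2 coupling with the enol triflate proceed with retention of alkene geometry, so the new chain ends up cis to the ester.

Step 6
Reactants: 9 methyl (2E)-6-methyl-3-(propan-2-yl)octa-2,6,7-trienoate
Product: 10 (2E)-6-methyl-3-(propan-2-yl)octa-2,6,7-trien-1-ol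
Conditions: i-Bu2AlH, CH2Cl2, −78 °C
Reagents that add atoms: none
Why: 1,2-Reduction of the conjugated ester to the allylic alcohol; the allene should not react.

Step 7
Reactants: 10 (2E)-6-methyl-3-(propan-2-yl)octa-2,6,7-trien-1-ol
Product: 11 [(2R,3R)-3-(3-methylpenta-3,4-dien-1-yl)-3-(propan-2-yl)oxiran-2-yl]methanol
Conditions: Ti(OiPr)4 (10 mol%), D-(−)-diethyl tartrate (12 mol%), t-BuOOH, 4 Å MS, CH2Cl2, −20 °C
Reagents that add atoms: tert-butyl hydroperoxide, CC(C)(C)OO
Why: Sharpless asymmetric epoxidation: the D-(−)-tartrate complex should deliver oxygen to the face of the (E)-trisubstituted allylic alcohol that gives the (2R,3R)-epoxide, which sets the configuration of the future C3 carbinol carbon.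

Step 8
Reactants: 11 [(2R,3R)-3-(3-methylpenta-3,4-dien-1-yl)-3-(propan-2-yl)oxiran-2-yl]methanol
Product: 12 (2S,3R)-3-(3-methylpenta-3,4-dien-1-yl)-3-(propan-2-yl)oxirane-2-carbaldehyde
Conditions: Dess–Martin periodinane, NaHCO3, CH2Cl2, 0 °C
Reagents that add atoms: none
Why: Dess–Martin oxidation of the primary epoxy alcohol to the aldehyde under buffered conditions that should not open the epoxide.

Step 9
Reactants: 12 (2S,3R)-3-(3-methylpenta-3,4-dien-1-yl)-3-(propan-2-yl)oxirane-2-carbaldehyde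
Product: 13 (2E)-1-[(2R,3R)-3-(3-methylpenta-3,4-dien-1-yl)-3-(propan-2-yl)oxiran-2-yl]but-2-en-1-ol (both carbinol epimers)
Conditions: (E)-1-bromoprop-1-ene, t-BuLi (2 equiv), Et2O, −78 °C; then 12, −78 °C
Reagents that add atoms: (E)-1-bromoprop-1-ene, C/C=C/Br
Why: 1,2-Addition of (E)-prop-1-enyllithium, formed with retention by bromine–lithium exchange, to the aldehyde; the new carbinol centre is oxidised in the next step, so its configuration does not matter.

Step 10
Reactants: 13 (2E)-1-[(2R,3R)-3-(3-methylpenta-3,4-dien-1-yl)-3-(propan-2-yl)oxiran-2-yl]but-2-en-1-ol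
Product: 14 (2E)-1-[(2S,3R)-3-(3-methylpenta-3,4-dien-1-yl)-3-(propan-2-yl)oxiran-2-yl]but-2-en-1-one
Conditions: Dess–Martin periodinane, NaHCO3, CH2Cl2, 0 °C
Reagents that add atoms: none
Why: Dess–Martin oxidation of the allylic alcohol to the α,β-epoxy enone.

Step 11
Reactants: 14 (2E)-1-[(2S,3R)-3-(3-methylpenta-3,4-dien-1-yl)-3-(propan-2-yl)oxiran-2-yl]but-2-en-1-one
Product: 15 (2E,6S)-6-hydroxy-9-methyl-6-(propan-2-yl)undeca-2,9,10-trien-4-one
Conditions: SmI2 (2.2 equiv), THF/MeOH, −90 °C
Reagents that add atoms: none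
Why: Reductive opening of the α,β-epoxy ketone by SmI2: the ketyl cleaves the Cα–O bond and the samarium enolate is protonated, so the tertiary carbinol keeps the configuration set in step 7.

Step 12
Reactants: 15 (2E,6S)-6-hydroxy-9-methyl-6-(propan-2-yl)undeca-2,9,10-trien-4-one
Product: 16 triethyl({(2E,4Z,6R)-9-methyl-6-(propan-2-yl)-6-[(triethylsilyl)oxy]undeca-2,4,9,10-tetraen-4-yl}oxy)silane
Conditions: Et3SiOTf (2.5 equiv), Et3N, CH2Cl2, −78 to 0 °C
Reagents that add atoms: triethylsilyl trifluoromethanesulfonate, CC[Si](CC)(CC)OS(=O)(=O)C(F)(F)F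
Why: Silylation protects the tertiary alcohol and, by soft α′-enolisation of the enone, should give the (Z)-configured 2-silyloxy diene, with the bulky quaternary carbon cis to the enol oxygen.

Step 13
Reactants: 16 triethyl({(2E,4Z,6R)-9-methyl-6-(propan-2-yl)-6-[(triethylsilyl)oxy]undeca-2,4,9,10-tetraen-4-yl}oxy)silane
Product: 17 triethyl({(3R,3aS,6R,8aR)-6,8a-dimethyl-3-(propan-2-yl)-3-[(triethylsilyl)oxy]-1,2,3,3a,6,8a-hexahydroazulen-4-yl}oxy)silane
Conditions: (JohnPhos)Au(MeCN)SbF6 (5 mol%), 4 Å MS, CH2Cl2, −20 °C to rt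
Reagents that add atoms: none
Why: Proposed new method: the cationic gold catalyst should turn the allene into a 2-aurated allyl cation whose fully substituted terminus C8a is attacked by the enol-silane carbon C3a, the vinyl-gold carbon C7 should then bond to C6 of the resulting silyloxy-allyl cation, and the gold carbene left at C8 should collapse by 1,2-hydride shift from C7 to the C7=C8 alkene, releasing the catalyst and restoring the C4 enol silane. The closest known reaction type is the gold- or platinum-catalysed intramolecular (4+3) cycloaddition of allene-tethered 1,3-dienes to trans-fused bicyclo[5.3.0]decadienes, extended here to a 2-silyloxy diene and to an allene terminus that becomes quaternary; the first bond has its own precedent in gold-catalysed carbocyclisations of silyl enol ethers. The five-membered ring closes 5-exo at the internal allene carbon and the seven-membered ring closes 7-endo at the allyl-cation terminus, both in one operation. C3a is set by the C3 stereocentre: allylic strain against the (Z)-enol silane should place the C3 silyloxy group on the C4 side and the isopropyl group on the C3a–H side of the forming ring, which gives the C3 oxygen trans to H-3a. C8a follows from the exo arrangement of the three-atom tether that makes the known cycloadditions trans-selective (the methyl group sits on the allyl terminus and costs the diene nothing), and C6 follows from the (E)-geometry of the diene terminus and suprafacial bonding, which place the C6 methyl cis to C3 and H-6 cis to H-3a. The step needs closure of C7 at C6 and not at C4 (a five-membered (3+2) product) and hydride shift and not alkyl shift at the carbene; the crowded, fully substituted surroundings of C4 and the electron-rich biaryl phosphine ligand, which favours the (4+3) path with hydride shift in the known cases, are relied on for this.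

Step 14
Reactants: 17 triethyl({(3R,3aS,6R,8aR)-6,8a-dimethyl-3-(propan-2-yl)-3-[(triethylsilyl)oxy]-1,2,3,3a,6,8a-hexahydroazulen-4-yl}oxy)silane
Product: 18 (3R,3aR,6S,8aR)-3-hydroxy-6,8a-dimethyl-3-(propan-2-yl)-1,2,3,3a,5,6-hexahydroazulen-4(8aH)-one
Conditions: HF·pyridine, pyridine, THF, 0 °C
Reagents that add atoms: none
Why: Fluoride-assisted protodesilylation converts the enol silane into the C4 ketone (protonation at C5) and frees the tertiary C3 alcohol without touching C3a.

Step 15
Reactants: 18 (3R,3aR,6S,8aR)-3-hydroxy-6,8a-dimethyl-3-(propan-2-yl)-1,2,3,3a,5,6-hexahydroazulen-4(8aH)-one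
Product: 19 (3R,3aS,4S,6S,8aR)-6,8a-dimethyl-3-(propan-2-yl)-1,2,3,3a,4,5,6,8a-octahydroazulene-3,4-diol
Conditions: Me4NBH(OAc)3, MeCN/AcOH, −30 °C
Reagents that add atoms: none
Why: Evans–Saksena reduction: the C3 hydroxyl binds the triacetoxyborohydride and should deliver hydride intramolecularly to the face of the C4 ketone on which it lies, giving the anti 1,3-diol with the C4 hydroxyl cis to H-3a.

Step 16
Reactants: 19 (3R,3aS,4S,6S,8aR)-6,8a-dimethyl-3-(propan-2-yl)-1,2,3,3a,4,5,6,8a-octahydroazulene-3,4-diol; 20 4-[(tert-butyldimethylsilyl)oxy]benzoic acid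
Product: 21 (3R,3aS,4S,6S,8aR)-3-hydroxy-6,8a-dimethyl-3-(propan-2-yl)-1,2,3,3a,4,5,6,8a-octahydroazulen-4-yl 4-[(tert-butyldimethylsilyl)oxy]benzoate
Conditions: DCC, DMAP (cat.), CH2Cl2, 0 °C to rt
Reagents that add atoms: none
Why: Steglich esterification should acylate the secondary C4 hydroxyl selectively, because the tertiary C3 hydroxyl is too hindered to react.

Step 17
Reactants: 21 (3R,3aS,4S,6S,8aR)-3-hydroxy-6,8a-dimethyl-3-(propan-2-yl)-1,2,3,3a,4,5,6,8a-octahydroazulen-4-yl 4-[(tert-butyldimethylsilyl)oxy]benzoate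
Product: 22 (3R,3aS,4S,6R,8aR)-3,6-dihydroxy-6,8a-dimethyl-3-(propan-2-yl)-1,2,3,3a,4,5,6,8a-octahydroazulen-4-yl 4-[(tert-butyldimethylsilyl)oxy]benzoate
Conditions: SeO2 (0.5 equiv), t-BuOOH, CH2Cl2, rt
Reagents that add atoms: tert-butyl hydroperoxide, CC(C)(C)OO
Why: Allylic hydroxylation by SeO2 (ene reaction at C8 with abstraction of H-6, then [2,3]-sigmatropic shift back to C6) is suprafacial, so the hydroxyl should replace H-6 with retention on the face anti to the angular methyl group; C6 carries the only allylic hydrogen because C8a is quaternary.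

Step 18
Reactants: 22 (3R,3aS,4S,6R,8aR)-3,6-dihydroxy-6,8a-dimethyl-3-(propan-2-yl)-1,2,3,3a,4,5,6,8a-octahydroazulen-4-yl 4-[(tert-butyldimethylsilyl)oxy]benzoate
Product: 23 (3R,3aS,4S,6R,8aR)-3,6-dihydroxy-6,8a-dimethyl-3-(propan-2-yl)-1,2,3,3a,4,5,6,8a-octahydroazulen-4-yl 4-hydroxybenzoate
Conditions: Bu4NF, AcOH, THF, 0 °C
Reagents that add atoms: none
Why: Buffered fluoride cleaves the aryl silyl ether and should leave the aryl ester and the two tertiary alcohols intact.

**Compound list**

1 | but-2-yn-1-ol | CC#CCO | starting material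
2 | 1-(but-2-yn-1-yloxy)-1-ethoxyethene (ketene acetal, not isolated) | C=C(OCC)OCC#CC | intermediate
3 | ethyl 3-methylpenta-3,4-dienoate | CCOC(=O)CC(C)=C=C | intermediate
4 | 3-methylpenta-3,4-dien-1-ol | OCCC(C)=C=C | intermediate
5 | 5-iodo-3-methylpenta-1,2-diene | ICCC(C)=C=C | intermediate
6 | methyl 4-methyl-3-oxopentanoate | COC(=O)CC(=O)C(C)C | starting material
7 | methyl (2Z)-4-methyl-3-{[(trifluoromethyl)sulfonyl]oxy}pent-2-enoate | COC(=O)/C=C(\OS(=O)(=O)C(F)(F)F)C(C)C | intermediate
8 | iodo(3-methylpenta-3,4-dien-1-yl)zinc (alkylzinc iodide, not isolated) | I[Zn]CCC(C)=C=C | intermediate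
9 | methyl (2E)-6-methyl-3-(propan-2-yl)octa-2,6,7-trienoate | COC(=O)/C=C(\CCC(C)=C=C)C(C)C | intermediate
10 | (2E)-6-methyl-3-(propan-2-yl)octa-2,6,7-trien-1-ol | OC/C=C(\CCC(C)=C=C)C(C)C | intermediate
11 | [(2R,3R)-3-(3-methylpenta-3,4-dien-1-yl)-3-(propan-2-yl)oxiran-2-yl]methanol | C=C=C(C)CC[C@]1(C(C)C)O[C@@H]1CO | intermediate
12 | (2S,3R)-3-(3-methylpenta-3,4-dien-1-yl)-3-(propan-2-yl)oxirane-2-carbaldehyde | C=C=C(C)CC[C@]1(C(C)C)O[C@@H]1C=O | intermediate
13 | (2E)-1-[(2R,3R)-3-(3-methylpenta-3,4-dien-1-yl)-3-(propan-2-yl)oxiran-2-yl]but-2-en-1-ol (both carbinol epimers) | C=C=C(C)CC[C@]1(C(C)C)O[C@@H]1C(O)/C=C/C | intermediate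
14 | (2E)-1-[(2S,3R)-3-(3-methylpenta-3,4-dien-1-yl)-3-(propan-2-yl)oxiran-2-yl]but-2-en-1-one | C=C=C(C)CC[C@]1(C(C)C)O[C@@H]1C(=O)/C=C/C | intermediate
15 | (2E,6S)-6-hydroxy-9-methyl-6-(propan-2-yl)undeca-2,9,10-trien-4-one | C=C=C(C)CC[C@@](O)(C(C)C)CC(=O)/C=C/C | intermediate
16 | triethyl({(2E,4Z,6R)-9-methyl-6-(propan-2-yl)-6-[(triethylsilyl)oxy]undeca-2,4,9,10-tetraen-4-yl}oxy)silane | C=C=C(C)CC[C@@](O[Si](CC)(CC)CC)(C(C)C)/C=C(\O[Si](CC)(CC)CC)/C=C/C | intermediate
17 | triethyl({(3R,3aS,6R,8aR)-6,8a-dimethyl-3-(propan-2-yl)-3-[(triethylsilyl)oxy]-1,2,3,3a,6,8a-hexahydroazulen-4-yl}oxy)silane | CC(C)[C@]1(O[Si](CC)(CC)CC)CC[C@]2(C)C=C[C@@H](C)C=C(O[Si](CC)(CC)CC)[C@H]21 | intermediate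
18 | (3R,3aR,6S,8aR)-3-hydroxy-6,8a-dimethyl-3-(propan-2-yl)-1,2,3,3a,5,6-hexahydroazulen-4(8aH)-one | CC(C)[C@]1(O)CC[C@]2(C)C=C[C@@H](C)CC(=O)[C@H]21 | intermediate
19 | (3R,3aS,4S,6S,8aR)-6,8a-dimethyl-3-(propan-2-yl)-1,2,3,3a,4,5,6,8a-octahydroazulene-3,4-diol | CC(C)[C@]1(O)CC[C@]2(C)C=C[C@@H](C)C[C@H](O)[C@H]21 | intermediate
20 | 4-[(tert-butyldimethylsilyl)oxy]benzoic acid | CC(C)(C)[Si](C)(C)Oc1ccc(C(=O)O)cc1 | starting material
21 | (3R,3aS,4S,6S,8aR)-3-hydroxy-6,8a-dimethyl-3-(propan-2-yl)-1,2,3,3a,4,5,6,8a-octahydroazulen-4-yl 4-[(tert-butyldimethylsilyl)oxy]benzoate | CC(C)[C@]1(O)CC[C@]2(C)C=C[C@@H](C)C[C@H](OC(=O)c3ccc(O[Si](C)(C)C(C)(C)C)cc3)[C@H]21 | intermediate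
22 | (3R,3aS,4S,6R,8aR)-3,6-dihydroxy-6,8a-dimethyl-3-(propan-2-yl)-1,2,3,3a,4,5,6,8a-octahydroazulen-4-yl 4-[(tert-butyldimethylsilyl)oxy]benzoate | CC(C)[C@]1(O)CC[C@]2(C)C=C[C@](C)(O)C[C@H](OC(=O)c3ccc(O[Si](C)(C)C(C)(C)C)cc3)[C@H]21 | intermediate
23 | (3R,3aS,4S,6R,8aR)-3,6-dihydroxy-6,8a-dimethyl-3-(propan-2-yl)-1,2,3,3a,4,5,6,8a-octahydroazulen-4-yl 4-hydroxybenzoate | CC(C)[C@]1(O)CC[C@]2(C)C=C[C@](C)(O)C[C@H](OC(=O)c3ccc(O)cc3)[C@H]21 | target

**Step count and risks**

Total step count: 18. Longest linear sequence: 17 steps (steps 1–3 and 5–18, from but-2-yn-1-ol).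

Steps most likely to fail:

1. Step 13 (proposed new method). The aurated intermediate may be protonated, or may close at C4 to a five-membered ring, before the C6–C7 bond forms, and facial control at C3a or C8a may be incomplete. The fallback separates the two ring closures and uses known reaction types; it sets out from 16 and comes back to the route at 18. The same cationic gold catalyst with methanol as proton source (CH2Cl2, 0 °C) should stop after the 5-exo carbocyclisation of the enol silane onto the allene and protodeauration, giving (2E)-1-[(1R,2R,5R)-2-ethenyl-2-methyl-5-(propan-2-yl)-5-[(triethylsilyl)oxy]cyclopentyl]but-2-en-1-one F1. Rhodium-catalysed asymmetric 1,4-addition of potassium vinyltrifluoroborate ([Rh(cod)2]BF4, the BINAP enantiomer that gives the (3S) centre, toluene/H2O, 100 °C) then sets C6 under catalyst control in (3S)-1-[(1R,2R,5R)-2-ethenyl-2-methyl-5-(propan-2-yl)-5-[(triethylsilyl)oxy]cyclopentyl]-3-methylpent-4-en-1-one F2. Ring-closing metathesis with the second-generation Grubbs catalyst (CH2Cl2, 40 °C) closes the seven-membered ring at C7=C8 to (3R,3aR,6S,8aR)-6,8a-dimethyl-3-(propan-2-yl)-3-[(triethylsilyl)oxy]-1,2,3,3a,5,6-hexahydroazulen-4(8aH)-one F3, and HF·pyridine gives 18.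

2. Step 17. The ene reaction at the hindered disubstituted alkene may be too slow, so that unselective oxidation takes over. The fallback reaches the same tertiary allylic alcohol through an epoxide; it sets out from 21 and comes back at 22. Isomerisation of the C7=C8 double bond into the trisubstituted C6=C7 position (RuHCl(CO)(PPh3)3 cat., toluene, 80 °C; C8a is quaternary, so the bond can only move towards C6) should give (3R,3aS,4S,8aR)-3-hydroxy-6,8a-dimethyl-3-(propan-2-yl)-1,2,3,3a,4,5,8,8a-octahydroazulen-4-yl 4-[(tert-butyldimethylsilyl)oxy]benzoate F4. Epoxidation with mCPBA (CH2Cl2, NaHCO3, 0 °C) on the face anti to the angular methyl group should give the 6,7-epoxide with the oxygen cis to H-3a F5. Opening at C7 with PhSeNa ((PhSe)2, NaBH4, EtOH) gives the 6-hydroxy-7-phenylselanyl compound F6, and oxidation with H2O2 followed by selenoxide syn-elimination towards C8 gives 22.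

3. Step 11. Over-reduction of the enone or retro-aldol cleavage of the β-hydroxy ketone may occur under the reducing conditions. The fallback opens the epoxide before the enone exists; it sets out from 11 and comes back at 15. NaAlH2(OCH2CH2OMe)2 (THF, 0 °C) should open the epoxy alcohol at the carbon next to the carbinol to give (3S)-6-methyl-3-(propan-2-yl)octa-6,7-diene-1,3-diol F7. TEMPO/PhI(OAc)2 oxidises the primary alcohol to (3S)-3-hydroxy-6-methyl-3-(propan-2-yl)octa-6,7-dienal F8. (E)-Prop-1-enyllithium (excess, Et2O, −78 °C) gives (2E,6S)-9-methyl-6-(propan-2-yl)undeca-2,9,10-triene-4,6-diol F9, and MnO2 (CH2Cl2, rt) oxidises the allylic alcohol to 15.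

**Further compounds**

F1 | step 13 | (2E)-1-[(1R,2R,5R)-2-ethenyl-2-methyl-5-(propan-2-yl)-5-[(triethylsilyl)oxy]cyclopentyl]but-2-en-1-one | CC(C)[C@]1(O[Si](CC)(CC)CC)CC[C@](C)(C=C)[C@H]1C(=O)/C=C/C
F2 | step 13 | (3S)-1-[(1R,2R,5R)-2-ethenyl-2-methyl-5-(propan-2-yl)-5-[(triethylsilyl)oxy]cyclopentyl]-3-methylpent-4-en-1-one | CC(C)[C@]1(O[Si](CC)(CC)CC)CC[C@](C)(C=C)[C@H]1C(=O)C[C@H](C)C=C
F3 | step 13 | (3R,3aR,6S,8aR)-6,8a-dimethyl-3-(propan-2-yl)-3-[(triethylsilyl)oxy]-1,2,3,3a,5,6-hexahydroazulen-4(8aH)-one | CC(C)[C@]1(O[Si](CC)(CC)CC)CC[C@]2(C)C=C[C@@H](C)CC(=O)[C@H]21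
F4 | step 17 | (3R,3aS,4S,8aR)-3-hydroxy-6,8a-dimethyl-3-(propan-2-yl)-1,2,3,3a,4,5,8,8a-octahydroazulen-4-yl 4-[(tert-butyldimethylsilyl)oxy]benzoate | CC(C)[C@]1(O)CC[C@]2(C)CC=C(C)C[C@H](OC(=O)c3ccc(O[Si](C)(C)C(C)(C)C)cc3)[C@H]21
F5 | step 17 | 6,7-epoxide of F4 with the oxygen cis to H-3a | CC(C)[C@]1(O)CC[C@]2(C)C[C@@H]3O[C@]3(C)C[C@H](OC(=O)c4ccc(O[Si](C)(C)C(C)(C)C)cc4)[C@H]21
F6 | step 17 | 6-hydroxy-7-phenylselanyl compound from F5 (selenium trans to the C6 hydroxyl) | CC(C)[C@]1(O)CC[C@]2(C)C[C@@H]([Se]c3ccccc3)[C@](C)(O)C[C@H](OC(=O)c4ccc(O[Si](C)(C)C(C)(C)C)cc4)[C@H]21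
F7 | step 11 | (3S)-6-methyl-3-(propan-2-yl)octa-6,7-diene-1,3-diol | C=C=C(C)CC[C@@](O)(C(C)C)CCO
F8 | step 11 | (3S)-3-hydroxy-6-methyl-3-(propan-2-yl)octa-6,7-dienal | C=C=C(C)CC[C@@](O)(C(C)C)CC=O
F9 | step 11 | (2E,6S)-9-methyl-6-(propan-2-yl)undeca-2,9,10-triene-4,6-diol (both C4 epimers) | C=C=C(C)CC[C@@](O)(C(C)C)CC(O)/C=C/C
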